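## Structural features

The target is a sesquineolignan built from two oxygen heterocycles joined by one methylene group. One is a 3,4,5-trisubstituted oxolane with ring A (3-hydroxy-4-methoxyphenyl) on C5, CH2OH on C4 and the linking CH2 on C3. The other is a trans-2-aryl-3-hydroxymethyl-2,3-dihydrobenzofuran whose fused benzene (ring B) carries OMe at C4 and the linking CH2 at C6, and whose 2-aryl group is ring C (4-hydroxy-3-methoxyphenyl). The oxolane holds three contiguous stereocentres (5R aryl trans to the 4S hydroxymethyl group, which is cis to the 3S side chain) and the dihydrofuran two (2S,3R, trans). The two sets are insulated by the CH2 group and ring B, so each must be set in the absolute sense. Both benzylic C–O bonds are p-alkoxybenzylic ethers: acid ionises them, and once ring B is an electron-rich resorcinol diether it can capture the oxolane cation to give an aryltetralin; long hydrogenolysis cleaves them. The phenols are oxidation-sensitive, and C3 of the dihydrofuran can epimerise or eliminate the ring oxygen while it carries a carbonyl group. The real difficulty is ring B, a 1,2,3,5-tetrasubstituted benzene with two differently bound oxygens on either side of C3a, together with absolute control of C2/C3. The feature used is that C3a lies between C4 (OMe) and C7a (ring O): it is C2 of a 5-substituted cyclohexane-1,3-dione, whose central carbon and one enol oxygen can add across the alkene of a ferulic acid derivative, the other carbonyl becoming the C4 methoxy carbon on aromatisation.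

## Logic of the disconnections

**30 ⇒ 29.** The two aryl O–CH2Ph bonds are cut. The phenols must be masked through the oxidation of step 12 and every basic step. Nothing is gained in skeleton, but it demands a hydrogenolysis that stops before the ring benzylic C–O bonds react. For that reason no alkyl benzyl ether is carried: the oxolane CH2OH stays free from 18 onward.

**29 ⇒ 28.** The C3 hydroxymethyl group is traced back to the C3 acyl group, i.e. the exocyclic C–N bond of the imide. The carbonyl is what made the alkene partner reactive and held the controller. The demand is hydride attack at the exocyclic carbonyl only, without epimerisation of C3, returning 21.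

**28 ⇒ 27 ⇒ 24.** The aryl O–CH3 bond is cut, then the aromatic unsaturation of ring B is removed (C4–OH back to C4=O, C5=C6 back to CH2–CH). This lowers ring B to the dihydroresorcinol oxidation level at which C3a is the central carbon of a 1,3-dione. The demand is a dehydrogenation that uses neither acid (p-alkoxybenzylic ethers beside a nascent electron-rich ring B) nor a base that reaches C3–H.

**24 ⇒ 18 + 23.** C3–C3a and O1–C2 are cut. This is the one place where the two halves can be joined while both dihydrofuran stereocentres and the heterocycle are formed in a single operation. 18 then carries the complete oxolane triad and 23 is two steps from 19. The forward step needs regiocontrol (carbon to the carbonyl-side alkene carbon), facial control from the auxiliary, trans closure, and tolerance of a free primary hydroxyl.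

**23 ⇒ 20 + 21; 20 ⇒ 19.** The imide N–C(O) bond and the aryl O–CH2Ph bond are cut, leaving a commercial acid and a commercial auxiliary. The only demand is acylation without E/Z loss.

**18 ⇒ 14 + 15.** In dione numbering, C4–C5 (Michael bond) and C2–C3 (Claisen bond) are cut, and a CO2Me group is restored at C4. Ring B collapses to an enone and a malonate. The demand is that the hydroxyl is silylated while the enone is exposed to base (otherwise it adds to the enone), and that the acidic finish removes the silyl group so that no separate deprotection is needed.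

**14 ⇒ 12 + 13.** The C=C bond is cut (cross-metathesis), so the enone comes from an allyl group in one step, with no aldehyde and no aldol with acetone. The demand is E-selectivity and tolerance of ethers.

**12 ⇒ 11 ⇒ 10 ⇒ 9 ⇒ 7 + 8.** The O–Si bond is cut, then the oxolane O1–C2 (benzylic) bond, then the lactone is restored, then the Cα–C(carbinol) aldol bond is cut. The oxolane becomes a β-allyl butyrolactone and an aldehyde. The demand is trans aldol addition on the lactone (which becomes the 3,4-cis relation of the oxolane) and ring closure through the benzylic cation that places the aryl group trans to its neighbour whatever the carbinol configuration.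

**7 ⇒ 5 ⇒ 3 + 4; 3 ⇒ 1 + 2.** The lactone C–O bond and the Cα–CH2 bond of the alkylation are cut, then the N-acyl bond. The single stereocentre that controls the whole oxolane comes from an Evans alkylation. The demand is the (R)-auxiliary, because the acetate arm is the electrophile.

## Other disconnections considered

**Alternative 1:** Ring B by benzannulation.
- Cut: C3a–C7a and C4–C5 of ring B (the C7–C7a bond re-forms by electrocyclisation).
- Forward step: heating cyclobutenone A2 with siloxyalkyne A3 gives a vinylketene, which undergoes [2+2] addition to the ynol ether, 4π opening and 6π closure to phenol A1.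
- In favour: ring B arrives aromatic with its two oxygens already differentiated (free OH against OSi(iPr)3), so no dehydrogenation follows the union; on this point it is better than the chosen plan. No stereocentre is made in the union, so the C2/C3 pair can be set beforehand by established aldol chemistry; on certainty of absolute control it is also better. The step is thermal and reagent-free.
- Against: both partners are elaborate. A2 needs a ketene-type [2+2] on an oxolanyl alkyne and is sensitive. A3 is an ynol silyl ether with two stereocentres that must be made by ester homologation and is labile to heat and moisture. After the union the dihydrofuran still has to be closed at the benzylic carbon, the silyl ether exchanged for methyl, and an alkyl benzyl ether removed by the slow hydrogenolysis the chosen plan avoids.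
- Comparison: equally convergent; mechanistically better precedented; poorer in step economy by an estimated five to eight steps.

**Alternative 2:** Carbene C–H insertion.
- Cut: C2–C3 of the dihydrofuran.
- Forward step: diazo ester A5 with Rh2(PTTL)4 (enantiomer matched to the required C2 configuration) inserts into the benzylic ether C–H to give the cis ester, and DBU turns it into trans ester A4.
- In favour: absolute control is catalytic and the reaction type is established on exactly this substrate class; here it is better than the chosen plan, whose auxiliary control is unproven. Ring B is aromatic throughout, which is also better.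
- Against: A5 needs a benzene ring with four substituents and three distinguishable oxygens (methyl ether, benzylic ether, triflate), which costs steps on a symmetrical precursor. A4 must then be joined to the oxolane by an sp2–sp3 coupling of the triflate with an oxolanylmethyl zinc or boron reagent under zerovalent palladium, a second strategic C–C bond formation with a β-hydride elimination risk.
- Comparison: convergence and estimated step count are about equal to the chosen plan. The chosen plan forms two bonds in the union and takes both ring B oxygens from the dione without differentiation work.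

**Alternative 3:** Carbonyl ylide cycloaddition.
- Cut: C2–C3 and C4–C5 of the oxolane (oxolane numbering with the aryl group on C2).
- Forward step: CsF turns chloro ether A7 into the carbonyl ylide, which adds to butenolide A8 anti to the menthyloxy group to give bicyclic lactone A6.
- In favour: the whole oxolane with its three stereocentres in one step from a short ylide precursor and a chiral-pool butenolide, against steps 1 to 6 here; on step economy for this half it is clearly better.
- Against: the orientation of the unsymmetrical, non-stabilised ylide (which carbon bonds to the carbonyl-side alkene carbon, and aryl exo or endo) is not secured, so isomer mixtures are likely. The acetal carbon of A6 is the future ArCH2 carbon; once unmasked it is an aldehyde on a stereocentre that is cis to its neighbour and can epimerise, and it is one carbon short of the enone needed for the dione, so a homologation would be required.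
- Comparison: it solves only the oxolane and leaves ring B and C2/C3 untouched. It competes with steps 1 to 6, not with the key step, and trades their reliable stereocontrol for brevity.

Key step: step 12

Remark: the carbinol carbon of 9 and 10, the ring carbons of 16 and 17, and C6 of 24 and 25 form as epimer mixtures and are written without configuration; all are cleared later (steps 6, 9 and 13).

## Route

Step 1
Reactants: 1 (R)-4-benzyl-1,3-oxazolidin-2-one; 2 pent-4-enoyl chloride
Product: 3 (4R)-4-benzyl-3-(pent-4-enoyl)-1,3-oxazolidin-2-one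
Conditions: n-BuLi, THF, −78 °C; then 2, −78 to 0 °C
Reagents that add atoms: none
Why: N-acylation of the lithiated oxazolidinone by an acid chloride, the standard entry to Evans imides.

Step 2
Reactants: 3 (4R)-4-benzyl-3-(pent-4-enoyl)-1,3-oxazolidin-2-one; 4 tert-butyl bromoacetate
Product: 5 tert-butyl (3S)-3-{[(4R)-4-benzyl-2-oxo-1,3-oxazolidin-3-yl]carbonyl}hex-5-enoate
Conditions: NaN(SiMe3)2, THF, −78 °C; then 4, −78 to −40 °C
Reagents that add atoms: none
Why: Evans alkylation; the chelated Z-enolate is alkylated on the face away from the benzyl group, which with the (R)-auxiliary gives the (3S) centre that becomes oxolane C3 of the target.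

Step 3
Reactants: 5 tert-butyl (3S)-3-{[(4R)-4-benzyl-2-oxo-1,3-oxazolidin-3-yl]carbonyl}hex-5-enoate
Product: 7 (4S)-4-(prop-2-en-1-yl)oxolan-2-one, via tert-butyl (3S)-3-(hydroxymethyl)hex-5-enoate 6 (not isolated)
Conditions: LiBH4, MeOH (1 equiv), THF, 0 °C; aqueous work-up; crude 6: CF3CO2H, CH2Cl2, rt
Reagents that add atoms: none
Why: Reductive cleavage of the imide by LiBH4 spares the tert-butyl ester and returns 1; acid then lactonises the hydroxy ester with loss of the tert-butyl group; the stereocentre is not enolisable in 6 or 7.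

Step 4
Reactants: 7 (4S)-4-(prop-2-en-1-yl)oxolan-2-one; 8 3-(benzyloxy)-4-methoxybenzaldehyde
Product: 9 (3R,4S)-3-[(3-benzyloxy-4-methoxyphenyl)(hydroxy)methyl]-4-(prop-2-en-1-yl)oxolan-2-one (both carbinol epimers)
Conditions: LiN(iPr)2, THF, −78 °C; then 8, −78 °C; NH4Cl quench at −78 °C
Reagents that add atoms: none
Why: Aldol addition of the lactone lithium enolate; the aldehyde enters anti to the β-allyl group, fixing the α,β-trans lactone that becomes the 3,4-cis oxolane; the carbinol configuration is irrelevant because step 6 passes through the benzylic cation.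

Step 5
Reactants: 9 (3R,4S)-3-[(3-benzyloxy-4-methoxyphenyl)(hydroxy)methyl]-4-(prop-2-en-1-yl)oxolan-2-one
Product: 10 (2S,3S)-2-[(3-benzyloxy-4-methoxyphenyl)(hydroxy)methyl]-3-(prop-2-en-1-yl)butane-1,4-diol (both carbinol epimers)
Conditions: LiAlH4, THF, 0 °C
Reagents that add atoms: none
Why: Hydride reduction of the lactone to the diol; at 0 °C it is faster than retro-aldol of the alkoxide, and the two ring stereocentres are untouched.

Step 6
Reactants: 10 (2S,3S)-2-[(3-benzyloxy-4-methoxyphenyl)(hydroxy)methyl]-3-(prop-2-en-1-yl)butane-1,4-diol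
Product: 11 [(2R,3S,4S)-2-(3-benzyloxy-4-methoxyphenyl)-4-(prop-2-en-1-yl)oxolan-3-yl]methanol
Conditions: 10-camphorsulfonic acid (cat.), CH2Cl2, 0 °C to rt
Reagents that add atoms: none
Why: SN1 cycloetherification: the p-methoxybenzylic cation is captured by the primary hydroxyl four atoms away (5-exo closure; the other hydroxyl could only give an oxetane), and both carbinol epimers converge; the aryl group settles trans to the adjacent CH2OH because closure is reversible through the stabilised cation, giving (2R).

Step 7
Reactants: 11 [(2R,3S,4S)-2-(3-benzyloxy-4-methoxyphenyl)-4-(prop-2-en-1-yl)oxolan-3-yl]methanol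
Product: 12 tert-butyl{[(2R,3S,4S)-2-(3-benzyloxy-4-methoxyphenyl)-4-(prop-2-en-1-yl)oxolan-3-yl]methoxy}dimethylsilane
Conditions: TBSCl, imidazole, DMF, rt
Reagents that add atoms: tert-butyldimethylsilyl chloride (TBSCl), CC(C)(C)[Si](C)(C)Cl
Why: Silylation of the only hydroxyl; the ether is needed just while the enone of 14 meets base (a free hydroxyl would add to it in a 6-exo oxa-Michael reaction) and is shed in the acid finish of step 9.

Step 8
Reactants: 12 tert-butyl{[(2R,3S,4S)-2-(3-benzyloxy-4-methoxyphenyl)-4-(prop-2-en-1-yl)oxolan-3-yl]methoxy}dimethylsilane; 13 but-3-en-2-one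
Product: 14 (3E)-5-[(3S,4S,5R)-5-(3-benzyloxy-4-methoxyphenyl)-4-({[tert-butyl(dimethyl)silyl]oxy}methyl)oxolan-3-yl]pent-3-en-2-one
Conditions: 13 (3 equiv), second-generation Hoveyda–Grubbs catalyst RuCl2(H2IMes)(=CH-C6H4-2-OiPr) (3 mol%), CH2Cl2, 40 °C
Reagents that add atoms: none
Why: Olefin cross-metathesis of a terminal alkene with an electron-poor vinyl ketone is selective for the cross product and gives the E-enone; it replaces ozonolysis plus aldol condensation.

Step 9
Reactants: 14 (3E)-5-[(3S,4S,5R)-5-(3-benzyloxy-4-methoxyphenyl)-4-({[tert-butyl(dimethyl)silyl]oxy}methyl)oxolan-3-yl]pent-3-en-2-one; 15 dimethyl malonate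
Product: 18 5-{[(3S,4S,5R)-5-(3-benzyloxy-4-methoxyphenyl)-4-(hydroxymethyl)oxolan-3-yl]methyl}cyclohexane-1,3-dione, via silylated dioxocyclohexanecarboxylic methyl ester 16 (not isolated), via silylated dioxocyclohexanecarboxylic acid 17 (not isolated)
Conditions: 15, NaOMe, MeOH, reflux; aq. NaOH, reflux; MeOH evaporated; 2 M HCl to pH 1, THF–H2O, 50 °C
Reagents that add atoms: none
Why: Michael addition of sodium malonate to the enone, Claisen (Dieckmann-type) closure of the methyl ketone onto an ester, saponification and decarboxylation of the β-keto acid form the classical synthesis of 5-substituted dihydroresorcinols; the dilute acid that decarboxylates also removes the silyl ether, and before ring B exists the oxolane can only re-close to itself.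

Step 10
Reactants: 19 ferulic acid
Product: 20 (2E)-3-(4-benzyloxy-3-methoxyphenyl)prop-2-enoic acid
Conditions: BnBr, NaOH, EtOH–H2O, reflux; then HCl to pH 2
Reagents that add atoms: benzyl bromide, BrCc1ccccc1
Why: Williamson etherification of the phenoxide in the presence of the much less nucleophilic carboxylate; any benzyl ester formed is saponified under the same conditions.

Step 11
Reactants: 20 (2E)-3-(4-benzyloxy-3-methoxyphenyl)prop-2-enoic acid; 21 enantiopure 4-benzyl-1,3-oxazolidin-2-one
Product: 23 4-benzyl-3-[(2E)-3-(4-benzyloxy-3-methoxyphenyl)prop-2-enoyl]-1,3-oxazolidin-2-one, via mixed pivalic anhydride 22 (not isolated)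
Conditions: t-BuCOCl, Et3N, THF, −20 °C; then 21, LiCl, rt
Reagents that add atoms: none
Why: N-acylation of the oxazolidinone by a mixed pivalic anhydride with LiCl/Et3N activation; attack goes to the unhindered cinnamoyl carbonyl and the E-alkene is not touched.

Step 12
Reactants: 18 5-{[(3S,4S,5R)-5-(3-benzyloxy-4-methoxyphenyl)-4-(hydroxymethyl)oxolan-3-yl]methyl}cyclohexane-1,3-dione; 23 4-benzyl-3-[(2E)-3-(4-benzyloxy-3-methoxyphenyl)prop-2-enoyl]-1,3-oxazolidin-2-one
Product: 24 4-benzyl-3-{[(2S,3S)-2-(4-benzyloxy-3-methoxyphenyl)-6-{[(3S,4S,5R)-5-(3-benzyloxy-4-methoxyphenyl)-4-(hydroxymethyl)oxolan-3-yl]methyl}-4-oxo-2,3,4,5,6,7-hexahydro-1-benzofuran-3-yl]carbonyl}-1,3-oxazolidin-2-one (both C6 epimers)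
Conditions: Mn(OAc)3·2H2O (2.2 equiv), Yb(OTf)3 (1.2 equiv), 23 (1.5 equiv), CF3CH2OH–CH2Cl2, 0 °C
Reagents that add atoms: none
Why: Proposed new method: trivalent manganese oxidises the metal enolate of 18 to the electrophilic C2 radical, which adds to the alkene carbon next to the imide carbonyl of 23 (the styrene-like, more nucleophilic end) to give the p-benzyloxy-stabilised benzylic radical; a second equivalent of Mn(OAc)3 oxidises this to the cation, which the enol oxygen captures in a 5-exo-trig closure onto the quinone-methide-like cation, so that C3a–C3 and then O1–C2 are formed and the dihydrofuran ring is closed. The closest known reaction type is the racemic Mn(OAc)3 or (NH4)2Ce(NO3)6 oxidative [3+2] annulation of cyclohexane-1,3-diones with styrenes, cinnamates and cinnamic amides, which gives trans-2-aryl dihydrofurans with this regiochemistry; lanthanide-triflate-promoted Mn(OAc)3 oxidations in CF3CH2OH and chelate-controlled radical additions to N-enoyl oxazolidinones are each known, but auxiliary control of this annulation is not. C3 is set in the C–C bond-forming step by the auxiliary: Yb(OTf)3 chelates the two imide carbonyls, the enoyl group sits s-cis, the benzyl group covers one face, and the radical enters on the opposite face; the auxiliary antipode that leaves the Cα-Si face open, and so gives (3S) as required, is the one used. C2 is set by C3: the cation closes with the aryl group trans to the acyl group, and reversible ionisation of the p-alkoxybenzylic C–O bond would correct a cis closure. Regioselectivity rests on benzylic radical stability and on the polarity match of an electrophilic radical with the electron-rich alkene terminus. Chemoselectivity rests on the 1,3-dione being by far the most easily oxidised group; the free hydroxyl is inert in an alcohol solvent. The two dione oxygens are equivalent, so either closes to the same product, and the C6 epimers converge in step 13.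

Step 13
Reactants: 24 4-benzyl-3-{[(2S,3S)-2-(4-benzyloxy-3-methoxyphenyl)-6-{[(3S,4S,5R)-5-(3-benzyloxy-4-methoxyphenyl)-4-(hydroxymethyl)oxolan-3-yl]methyl}-4-oxo-2,3,4,5,6,7-hexahydro-1-benzofuran-3-yl]carbonyl}-1,3-oxazolidin-2-one
Product: 27 4-benzyl-3-{[(2S,3S)-2-(4-benzyloxy-3-methoxyphenyl)-6-{[(3S,4S,5R)-5-(3-benzyloxy-4-methoxyphenyl)-4-(hydroxymethyl)oxolan-3-yl]methyl}-4-hydroxy-2,3-dihydro-1-benzofuran-3-yl]carbonyl}-1,3-oxazolidin-2-one, via bis(trimethylsilyl) dienol ether 25 (not isolated), via O-trimethylsilyl phenol 26 (not isolated)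
Conditions: Me3SiCl (3 equiv), LiN(iPr)2 (2.3 equiv), THF, −78 °C; then Pd(OAc)2 (1.1 equiv), MeCN, rt; aq. citric acid work-up
Reagents that add atoms: none
Why: Saegusa–Ito oxidation: kinetic enolisation of the vinylogous ester with in-situ silylation (the hydroxyl is capped as well) gives a silyl dienol ether that divalent palladium dehydrogenates to the dienone, which tautomerises to the phenol; either enolisation site leads to the same arene, and C3–H is shielded from the base by the A(1,3) strain that protects α-branched N-acyl oxazolidinones. No acid is present, so neither benzylic ether can ionise toward the new electron-rich ring B.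

Step 14
Reactants: 27 4-benzyl-3-{[(2S,3S)-2-(4-benzyloxy-3-methoxyphenyl)-6-{[(3S,4S,5R)-5-(3-benzyloxy-4-methoxyphenyl)-4-(hydroxymethyl)oxolan-3-yl]methyl}-4-hydroxy-2,3-dihydro-1-benzofuran-3-yl]carbonyl}-1,3-oxazolidin-2-one
Product: 28 4-benzyl-3-{[(2S,3S)-2-(4-benzyloxy-3-methoxyphenyl)-6-{[(3S,4S,5R)-5-(3-benzyloxy-4-methoxyphenyl)-4-(hydroxymethyl)oxolan-3-yl]methyl}-4-methoxy-2,3-dihydro-1-benzofuran-3-yl]carbonyl}-1,3-oxazolidin-2-one
Conditions: MeI, K2CO3, acetone, rt
Reagents that add atoms: iodomethane (MeI), CI
Why: Williamson methylation of the phenoxide; carbonate does not alkylate the primary alcohol and is too weak to deprotonate the hindered C3–H.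

Step 15
Reactants: 28 4-benzyl-3-{[(2S,3S)-2-(4-benzyloxy-3-methoxyphenyl)-6-{[(3S,4S,5R)-5-(3-benzyloxy-4-methoxyphenyl)-4-(hydroxymethyl)oxolan-3-yl]methyl}-4-methoxy-2,3-dihydro-1-benzofuran-3-yl]carbonyl}-1,3-oxazolidin-2-one
Product: 29 [(2S,3R)-2-(4-benzyloxy-3-methoxyphenyl)-6-{[(3S,4S,5R)-5-(3-benzyloxy-4-methoxyphenyl)-4-(hydroxymethyl)oxolan-3-yl]methyl}-4-methoxy-2,3-dihydro-1-benzofuran-3-yl]methanol
Conditions: LiBH4, H2O (1 equiv), Et2O–THF, 0 °C
Reagents that add atoms: none
Why: Reductive cleavage of the N-acyl oxazolidinone to the primary alcohol with release of 21; C3 keeps its geometry and its descriptor changes from S to R only because CH2OH ranks below C2.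

Step 16
Reactants: 29 [(2S,3R)-2-(4-benzyloxy-3-methoxyphenyl)-6-{[(3S,4S,5R)-5-(3-benzyloxy-4-methoxyphenyl)-4-(hydroxymethyl)oxolan-3-yl]methyl}-4-methoxy-2,3-dihydro-1-benzofuran-3-yl]methanol
Product: 30 [(2S,3R)-2-(4-hydroxy-3-methoxyphenyl)-6-{[(3S,4S,5R)-5-(3-hydroxy-4-methoxyphenyl)-4-(hydroxymethyl)oxolan-3-yl]methyl}-4-methoxy-2,3-dihydro-1-benzofuran-3-yl]methanol
Conditions: H2 (1 atm), 10% Pd/C, EtOAc–EtOH, rt, stopped at full conversion
Reagents that add atoms: none
Why: Hydrogenolysis of two aryl benzyl ethers, the fastest benzyl ethers to cleave; no alkyl benzyl ether is present, so the reaction can be stopped well before the ring benzylic C–O bonds are attacked.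

## Compound list

1 | (R)-4-benzyl-1,3-oxazolidin-2-one | O=C1N[C@H](Cc2ccccc2)CO1 | starting material
2 | pent-4-enoyl chloride | C=CCCC(=O)Cl | starting material
3 | (4R)-4-benzyl-3-(pent-4-enoyl)-1,3-oxazolidin-2-one | C=CCCC(=O)N1C(=O)OC[C@H]1Cc1ccccc1 | intermediate
4 | tert-butyl bromoacetate | CC(C)(C)OC(=O)CBr | starting material
5 | tert-butyl (3S)-3-{[(4R)-4-benzyl-2-oxo-1,3-oxazolidin-3-yl]carbonyl}hex-5-enoate | C=CC[C@@H](CC(=O)OC(C)(C)C)C(=O)N1C(=O)OC[C@H]1Cc1ccccc1 | intermediate
6 | tert-butyl (3S)-3-(hydroxymethyl)hex-5-enoate (not isolated) | C=CC[C@@H](CC(=O)OC(C)(C)C)CO | intermediate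
7 | (4S)-4-(prop-2-en-1-yl)oxolan-2-one | O=C1OC[C@@H](CC=C)C1 | intermediate
8 | 3-(benzyloxy)-4-methoxybenzaldehyde | COc1ccc(C=O)cc1OCc1ccccc1 | starting material
9 | (3R,4S)-3-[(3-benzyloxy-4-methoxyphenyl)(hydroxy)methyl]-4-(prop-2-en-1-yl)oxolan-2-one, both carbinol epimers | O=C1OC[C@@H](CC=C)[C@@H]1C(O)c1ccc(OC)c(OCc2ccccc2)c1 | intermediate
10 | (2S,3S)-2-[(3-benzyloxy-4-methoxyphenyl)(hydroxy)methyl]-3-(prop-2-en-1-yl)butane-1,4-diol, both carbinol epimers | OC[C@@H](CC=C)[C@@H](CO)C(O)c1ccc(OC)c(OCc2ccccc2)c1 | intermediate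
11 | [(2R,3S,4S)-2-(3-benzyloxy-4-methoxyphenyl)-4-(prop-2-en-1-yl)oxolan-3-yl]methanol | COc1ccc([C@@H]2OC[C@@H](CC=C)[C@H]2CO)cc1OCc1ccccc1 | intermediate
12 | tert-butyl{[(2R,3S,4S)-2-(3-benzyloxy-4-methoxyphenyl)-4-(prop-2-en-1-yl)oxolan-3-yl]methoxy}dimethylsilane | COc1ccc([C@@H]2OC[C@@H](CC=C)[C@H]2CO[Si](C)(C)C(C)(C)C)cc1OCc1ccccc1 | intermediate
13 | but-3-en-2-one (methyl vinyl ketone) | CC(=O)C=C | starting material
14 | (3E)-5-[(3S,4S,5R)-5-(3-benzyloxy-4-methoxyphenyl)-4-({[tert-butyl(dimethyl)silyl]oxy}methyl)oxolan-3-yl]pent-3-en-2-one | COc1ccc([C@@H]2OC[C@@H](C/C=C/C(C)=O)[C@H]2CO[Si](C)(C)C(C)(C)C)cc1OCc1ccccc1 | intermediate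
15 | dimethyl malonate | COC(=O)CC(=O)OC | starting material
16 | methyl 6-{[(3S,4S,5R)-5-(3-benzyloxy-4-methoxyphenyl)-4-({[tert-butyl(dimethyl)silyl]oxy}methyl)oxolan-3-yl]methyl}-2,4-dioxocyclohexane-1-carboxylate, ring epimers (not isolated) | COc1ccc([C@@H]2OC[C@@H](CC3CC(=O)CC(=O)C3C(=O)OC)[C@H]2CO[Si](C)(C)C(C)(C)C)cc1OCc1ccccc1 | intermediate
17 | 6-{[(3S,4S,5R)-5-(3-benzyloxy-4-methoxyphenyl)-4-({[tert-butyl(dimethyl)silyl]oxy}methyl)oxolan-3-yl]methyl}-2,4-dioxocyclohexane-1-carboxylic acid, ring epimers (not isolated) | COc1ccc([C@@H]2OC[C@@H](CC3CC(=O)CC(=O)C3C(=O)O)[C@H]2CO[Si](C)(C)C(C)(C)C)cc1OCc1ccccc1 | intermediate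
18 | 5-{[(3S,4S,5R)-5-(3-benzyloxy-4-methoxyphenyl)-4-(hydroxymethyl)oxolan-3-yl]methyl}cyclohexane-1,3-dione (fragment 1) | COc1ccc([C@@H]2OC[C@@H](CC3CC(=O)CC(=O)C3)[C@H]2CO)cc1OCc1ccccc1 | intermediate
19 | ferulic acid | COc1cc(/C=C/C(=O)O)ccc1O | starting material
20 | (2E)-3-(4-benzyloxy-3-methoxyphenyl)prop-2-enoic acid | COc1cc(/C=C/C(=O)O)ccc1OCc1ccccc1 | intermediate
21 | 4-benzyl-1,3-oxazolidin-2-one (the enantiomer that gives 24; auxiliary stereocentre left unspecified in the SMILES of 21, 23 to 28, F1 and F2) | O=C1NC(Cc2ccccc2)CO1 | starting material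
22 | (2E)-3-(4-benzyloxy-3-methoxyphenyl)prop-2-enoic 2,2-dimethylpropanoic anhydride (not isolated) | COc1cc(/C=C/C(=O)OC(=O)C(C)(C)C)ccc1OCc1ccccc1 | intermediate
23 | 4-benzyl-3-[(2E)-3-(4-benzyloxy-3-methoxyphenyl)prop-2-enoyl]-1,3-oxazolidin-2-one (fragment 2) | COc1cc(/C=C/C(=O)N2C(=O)OCC2Cc2ccccc2)ccc1OCc1ccccc1 | intermediate
24 | 4-benzyl-3-{[(2S,3S)-2-(4-benzyloxy-3-methoxyphenyl)-6-{[(3S,4S,5R)-5-(3-benzyloxy-4-methoxyphenyl)-4-(hydroxymethyl)oxolan-3-yl]methyl}-4-oxo-2,3,4,5,6,7-hexahydro-1-benzofuran-3-yl]carbonyl}-1,3-oxazolidin-2-one, both C6 epimers | COc1ccc([C@@H]2OC[C@@H](CC3CC(=O)C4=C(C3)O[C@H](c3ccc(OCc5ccccc5)c(OC)c3)[C@H]4C(=O)N3C(=O)OCC3Cc3ccccc3)[C@H]2CO)cc1OCc1ccccc1 | intermediate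
25 | 4-(trimethylsilyloxy)-2,3,6,7-tetrahydrobenzofuran (silyl dienol ether) of 24 with the oxolane CH2OH as its trimethylsilyl ether, both C6 epimers (not isolated) | COc1ccc([C@@H]2OC[C@@H](CC3C=C(O[Si](C)(C)C)C4=C(C3)O[C@H](c3ccc(OCc5ccccc5)c(OC)c3)[C@H]4C(=O)N3C(=O)OCC3Cc3ccccc3)[C@H]2CO[Si](C)(C)C)cc1OCc1ccccc1 | intermediate
26 | 4-hydroxy-2,3-dihydrobenzofuran 27 with the oxolane CH2OH still as its trimethylsilyl ether (not isolated) | COc1ccc([C@@H]2OC[C@@H](Cc3cc(O)c4c(c3)O[C@H](c3ccc(OCc5ccccc5)c(OC)c3)[C@H]4C(=O)N3C(=O)OCC3Cc3ccccc3)[C@H]2CO[Si](C)(C)C)cc1OCc1ccccc1 | intermediate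
27 | 4-benzyl-3-{[(2S,3S)-2-(4-benzyloxy-3-methoxyphenyl)-6-{[(3S,4S,5R)-5-(3-benzyloxy-4-methoxyphenyl)-4-(hydroxymethyl)oxolan-3-yl]methyl}-4-hydroxy-2,3-dihydro-1-benzofuran-3-yl]carbonyl}-1,3-oxazolidin-2-one | COc1ccc([C@@H]2OC[C@@H](Cc3cc(O)c4c(c3)O[C@H](c3ccc(OCc5ccccc5)c(OC)c3)[C@H]4C(=O)N3C(=O)OCC3Cc3ccccc3)[C@H]2CO)cc1OCc1ccccc1 | intermediate
28 | 4-benzyl-3-{[(2S,3S)-2-(4-benzyloxy-3-methoxyphenyl)-6-{[(3S,4S,5R)-5-(3-benzyloxy-4-methoxyphenyl)-4-(hydroxymethyl)oxolan-3-yl]methyl}-4-methoxy-2,3-dihydro-1-benzofuran-3-yl]carbonyl}-1,3-oxazolidin-2-one | COc1ccc([C@@H]2OC[C@@H](Cc3cc(OC)c4c(c3)O[C@H](c3ccc(OCc5ccccc5)c(OC)c3)[C@H]4C(=O)N3C(=O)OCC3Cc3ccccc3)[C@H]2CO)cc1OCc1ccccc1 | intermediate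
29 | [(2S,3R)-2-(4-benzyloxy-3-methoxyphenyl)-6-{[(3S,4S,5R)-5-(3-benzyloxy-4-methoxyphenyl)-4-(hydroxymethyl)oxolan-3-yl]methyl}-4-methoxy-2,3-dihydro-1-benzofuran-3-yl]methanol | COc1ccc([C@@H]2OC[C@@H](Cc3cc(OC)c4c(c3)O[C@H](c3ccc(OCc5ccccc5)c(OC)c3)[C@H]4CO)[C@H]2CO)cc1OCc1ccccc1 | intermediate
30 | [(2S,3R)-2-(4-hydroxy-3-methoxyphenyl)-6-{[(3S,4S,5R)-5-(3-hydroxy-4-methoxyphenyl)-4-(hydroxymethyl)oxolan-3-yl]methyl}-4-methoxy-2,3-dihydro-1-benzofuran-3-yl]methanol (CNP0242386.1) | COc1ccc([C@@H]2OC[C@@H](Cc3cc(OC)c4c(c3)O[C@H](c3ccc(O)c(OC)c3)[C@H]4CO)[C@H]2CO)cc1O | target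

## Step count and least certain steps

Total: 16 steps. Longest linear sequence: 14 steps (steps 1 to 9, then 12 to 16); steps 10 and 11 form the short branch.

**Step 12 (key step).** The most likely failure is poor facial selectivity, because acetate and the protic solvent compete for the Lewis acid and the imide is then not held in the chelated s-cis form. The second is low conversion, because the Lewis-acid-bound alkene is a poorer partner for an electrophilic radical and the dione radical then dimerises or is over-oxidised. Fallback: give up induction and use the established Lewis-acid-free annulation (Mn(OAc)3·2H2O in acetic acid at room temperature, or (NH4)2Ce(NO3)6 in acetonitrile), which is known for cyclohexane-1,3-diones and cinnamic amides. It sets out from 18 and 23 and should give 24 together with its diastereomer, the (2R,3R)-trans imide F1. The auxiliary then serves only as a resolving handle: the two differ at the centres next to the oxazolidinone and should separate by chromatography, and the route is rejoined at 24.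

**Step 13.** The most likely failure is at the palladium stage: protodesilylation of the labile silyl dienol ether back to 24 and incomplete or unclean dehydrogenation. Fallback: replace the palladium-mediated dehydrogenation by selenoxide elimination. Starting from 24, the lithium enolate (LiN(iPr)2, THF, −78 °C, hydroxyl carried as its alkoxide) is quenched with PhSeBr to give, after work-up, the 5-phenylselanyl ketone F2. Oxidation with H2O2 and pyridine in CH2Cl2 at 0 °C brings about syn-elimination (selenium enters anti to the C6 substituent and is therefore syn to C6–H), and the dienone tautomerises to 27, where the route is rejoined.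

**Step 9.** The most likely failure is incomplete Claisen closure or reversal of the Michael addition during the long basic stage, followed in the hot acidic stage by vinylogous ester formation at the dione or erosion of configuration at the benzylic oxolane carbon. Fallback: avoid malonate and decarboxylation. Starting from 14, a Mukaiyama–Michael addition of 1-methoxy-1-(trimethylsilyloxy)ethene (Sc(OTf)3 cat., CH2Cl2, −78 °C) should give methyl 5-oxohexanoate F3, which carries the silylated oxolanylmethyl group at C3. KOtBu in THF closes it by intramolecular Claisen condensation to the silylated dione F4, and Bu4NF in THF removes the silyl group to give 18, where the route is rejoined.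

**Step 15.** The most likely failure is hydride attack at the ring carbonyl of the oxazolidinone, because the exocyclic carbonyl sits on a hindered tertiary carbon; this would open the auxiliary to a hydroxy amide. Fallback: starting from 28, hydrolyse with LiOH/H2O2 in THF–H2O at 0 °C (hydroperoxide attacks the exocyclic carbonyl even of hindered imides) to the 2,3-dihydrobenzofuran-3-carboxylic acid F5, then reduce the acid with BH3·SMe2 in THF at 0 °C to 29, where the route is rejoined.

## Further compounds

F1 | step 12 | 4-benzyl-3-{[(2R,3R)-2-(4-benzyloxy-3-methoxyphenyl)-6-{[(3S,4S,5R)-5-(3-benzyloxy-4-methoxyphenyl)-4-(hydroxymethyl)oxolan-3-yl]methyl}-4-oxo-2,3,4,5,6,7-hexahydro-1-benzofuran-3-yl]carbonyl}-1,3-oxazolidin-2-one | COc1ccc([C@@H]2OC[C@@H](CC3CC(=O)C4=C(C3)O[C@@H](c3ccc(OCc5ccccc5)c(OC)c3)[C@@H]4C(=O)N3C(=O)OCC3Cc3ccccc3)[C@H]2CO)cc1OCc1ccccc1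
F2 | step 13 | 4-benzyl-3-{[(2S,3S)-2-(4-benzyloxy-3-methoxyphenyl)-6-{[(3S,4S,5R)-5-(3-benzyloxy-4-methoxyphenyl)-4-(hydroxymethyl)oxolan-3-yl]methyl}-4-oxo-5-(phenylselanyl)-2,3,4,5,6,7-hexahydro-1-benzofuran-3-yl]carbonyl}-1,3-oxazolidin-2-one | COc1ccc([C@@H]2OC[C@@H](CC3C([Se]c6ccccc6)C(=O)C4=C(C3)O[C@H](c3ccc(OCc5ccccc5)c(OC)c3)[C@H]4C(=O)N3C(=O)OCC3Cc3ccccc3)[C@H]2CO)cc1OCc1ccccc1
F3 | step 9 | methyl 3-{[(3S,4S,5R)-5-(3-benzyloxy-4-methoxyphenyl)-4-({[tert-butyl(dimethyl)silyl]oxy}methyl)oxolan-3-yl]methyl}-5-oxohexanoate | COc1ccc([C@@H]2OC[C@@H](CC(CC(C)=O)CC(=O)OC)[C@H]2CO[Si](C)(C)C(C)(C)C)cc1OCc1ccccc1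
F4 | step 9 | 5-{[(3S,4S,5R)-5-(3-benzyloxy-4-methoxyphenyl)-4-({[tert-butyl(dimethyl)silyl]oxy}methyl)oxolan-3-yl]methyl}cyclohexane-1,3-dione | COc1ccc([C@@H]2OC[C@@H](CC3CC(=O)CC(=O)C3)[C@H]2CO[Si](C)(C)C(C)(C)C)cc1OCc1ccccc1
F5 | step 15 | (2S,3S)-2-(4-benzyloxy-3-methoxyphenyl)-6-{[(3S,4S,5R)-5-(3-benzyloxy-4-methoxyphenyl)-4-(hydroxymethyl)oxolan-3-yl]methyl}-4-methoxy-2,3-dihydro-1-benzofuran-3-carboxylic acid | COc1ccc([C@@H]2OC[C@@H](Cc3cc(OC)c4c(c3)O[C@H](c3ccc(OCc5ccccc5)c(OC)c3)[C@H]4C(=O)O)[C@H]2CO)cc1OCc1ccccc1
A1 | alternative 1 | ring B phenol from the benzannulation: oxolanylmethyl group para to the open side chain, OSi(iPr)3 and OH on either side of it | COc1ccc([C@@H]2OC[C@@H](Cc3cc(O[Si](C(C)C)(C(C)C)C(C)C)c([C@H](COCc4ccccc4)[C@H](O[Si](C)(C)C(C)(C)C)c4ccc(OCc5ccccc5)c(OC)c4)c(O)c3)[C@H]2CO[Si](C)(C)C(C)(C)C)cc1OCc1ccccc1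
A2 | alternative 1 | 3-{[(3S,4S,5R)-5-(3-benzyloxy-4-methoxyphenyl)-4-({[tert-butyl(dimethyl)silyl]oxy}methyl)oxolan-3-yl]methyl}cyclobut-2-en-1-one | COc1ccc([C@@H]2OC[C@@H](CC3=CC(=O)C3)[C@H]2CO[Si](C)(C)C(C)(C)C)cc1OCc1ccccc1
A3 | alternative 1 | triisopropylsilyl ynol ether of 3-(benzyloxymethyl)-4-(4-benzyloxy-3-methoxyphenyl)-4-{[tert-butyl(dimethyl)silyl]oxy}but-1-yne, configuration as in A1 | CC(C)[Si](OC#C[C@H](COCc1ccccc1)[C@H](O[Si](C)(C)C(C)(C)C)c1ccc(OCc2ccccc2)c(OC)c1)(C(C)C)C(C)C
A4 | alternative 2 | methyl (2S,3S)-2-(4-benzyloxy-3-methoxyphenyl)-4-methoxy-6-[(trifluoromethylsulfonyl)oxy]-2,3-dihydro-1-benzofuran-3-carboxylate (trans) | FC(F)(F)S(=O)(=O)Oc1cc(OC)c2c(c1)O[C@H](c1ccc(OCc3ccccc3)c(OC)c1)[C@H]2C(=O)OC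
A5 | alternative 2 | methyl 2-diazo-2-{2-[(4-benzyloxy-3-methoxyphenyl)methoxy]-6-methoxy-4-[(trifluoromethylsulfonyl)oxy]phenyl}acetate | COC(=O)C(=[N+]=[N-])c1c(OC)cc(OS(=O)(=O)C(F)(F)F)cc1OCc1ccc(OCc2ccccc2)c(OC)c1
A6 | alternative 3 | 6-(3-benzyloxy-4-methoxyphenyl)-4-[(1R,2S,5R)-2-isopropyl-5-methylcyclohexyloxy]-3,7-dioxabicyclo[3.3.0]octan-2-one, cis-fused, aryl exo | COc1ccc([C@@H]2OC[C@H]3[C@H](O[C@@H]4C[C@H](C)CC[C@H]4C(C)C)OC(=O)[C@@H]23)cc1OCc1ccccc1
A7 | alternative 3 | 2-(benzyloxy)-4-{chloro[(trimethylsilyl)methoxy]methyl}-1-methoxybenzene | COc1ccc(C(Cl)OC[Si](C)(C)C)cc1OCc1ccccc1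
A8 | alternative 3 | (5R)-5-[(1R,2S,5R)-2-isopropyl-5-methylcyclohexyloxy]furan-2(5H)-one | O=C1C=C[C@H](O[C@@H]2C[C@H](C)CC[C@H]2C(C)C)O1
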